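## Retrosynthetic overview

- Numbering runs from C1 (alkyne CH) to C15 (ethyl CH3). The strategy rests on the C6 chloride and C7 acetoxy group, which are anti to each other, with the C7 oxygen 1,3-syn to the C9 oxygen of the 2,6-cis oxane (O, C9–C13).
- Key disconnection: C7–O and C6–Cl are made together by chlorocyclisation of a C9 tert-butyl carbonate onto an E C6=C7 alkene. The temporary 1,3-dioxan-2-one is the first ring formed.
- The oxane is the second ring, closed from the freed C9 hydroxyl and a C13 ethyl ketone by hemiketal reduction. C12–Br and C10–Cl then come from SN2 inversion of silyl-differentiated alcohols, and the E-enyne from a C3–C4 alkyne by hydrozirconation–iodination and Sonogashira coupling.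
- The precursor is joined at C7–C8 by opening a C8–C9 epoxide with an E-alkenylalane made from a skipped diyne. C12 comes from the lactone of the L-malic acid series; C10 and C9 come from vinyl addition and Sharpless epoxidation.

Key step: step 12

Remark: (S)-α-hydroxy-γ-butyrolactone, the lactone corresponding to L-malic acid with its β-carboxyl reduced, is taken as the commercial starting material.
Remark: step 4 gives both C10 epimers and step 5 converts only the (10S) one, so at most half of the material passes this point.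
Remark: the alkynyl TMS group is expected to be lost together with the carbonate in step 13; this is harmless because the free alkyne is needed in step 20.

## Route

Step 1
Reactants: 1 (S)-α-hydroxy-γ-butyrolactone
Product: 2 (3S)-3-(tert-butyldimethylsilyloxy)oxolan-2-one
Conditions: TBSCl, imidazole, DMF, 0 °C → rt
Reagents that add atoms: tert-butyldimethylsilyl chloride, CC(C)(C)[Si](C)(C)Cl
Why: Imidazole-mediated silylation of the secondary alcohol masks the C12 oxygen as the silyl ether that can later be cleaved before the C10 TBDPS ether, and C12 (S) is carried over unchanged from the lactone.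

Step 2
Reactants: 2 (3S)-3-(tert-butyldimethylsilyloxy)oxolan-2-one
Product: 3 (2S)-2-(tert-butyldimethylsilyloxy)-4-hydroxy-N-methoxy-N-methylbutanamide
Conditions: MeNHOMe·HCl, AlMe3, CH2Cl2, 0 °C → rt
Reagents that add atoms: N,O-dimethylhydroxylamine hydrochloride, CNOC.Cl
Why: Weinreb aminolysis of the lactone with the aluminium amide opens the ring at the acyl carbon, giving the C13 amide as a latent ethyl ketone and freeing the C10 primary alcohol without touching C12.

Step 3
Reactants: 3 (2S)-2-(tert-butyldimethylsilyloxy)-4-hydroxy-N-methoxy-N-methylbutanamide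
Product: 4 (2S)-2-(tert-butyldimethylsilyloxy)-N-methoxy-N-methyl-4-oxobutanamide
Conditions: Dess–Martin periodinane, NaHCO3, CH2Cl2, 0 °C → rt
Reagents that add atoms: none
Why: Dess–Martin oxidation under buffered, non-basic conditions should give the β-silyloxy aldehyde without elimination or epimerisation, and is run at once because the γ-hydroxy amide tends to relactonise.

Step 4
Reactants: 4 (2S)-2-(tert-butyldimethylsilyloxy)-N-methoxy-N-methyl-4-oxobutanamide; 5 vinylmagnesium bromide
Product: 6 (2S,4RS)-2-(tert-butyldimethylsilyloxy)-4-hydroxy-N-methoxy-N-methylhex-5-enamide (both C10 epimers)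
Conditions: THF, −78 °C; aq. NH4Cl at −78 °C
Reagents that add atoms: none
Why: Grignard addition at −78 °C is selective for the aldehyde over the Weinreb amide, and since no useful 1,3-induction is expected C10 is formed as both epimers and sorted in step 5.

Step 5
Reactants: 6 (2S,4RS)-2-(tert-butyldimethylsilyloxy)-4-hydroxy-N-methoxy-N-methylhex-5-enamide
Product: 7 (2S,4S)-2-(tert-butyldimethylsilyloxy)-4-hydroxy-N-methoxy-N-methyl-4-[(2R)-oxiran-2-yl]butanamide (9R,10S,12S in target numbering)
Conditions: Ti(OiPr)4, L-(+)-DIPT, TBHP, 4 Å MS, CH2Cl2, −20 °C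
Reagents that add atoms: tert-butyl hydroperoxide, CC(C)(C)OO
Why: In this Sharpless kinetic resolution the Ti(OiPr)4/L-(+)-DIPT system should epoxidise only the (10S) allylic alcohol, from the face that gives the erythro (9R,10S) epoxy alcohol, so C9 is set by the reagent and C10 is selected while the (10R) epimer stays behind as allylic alcohol and is removed by chromatography.

Step 6
Reactants: 7 (2S,4S)-2-(tert-butyldimethylsilyloxy)-4-hydroxy-N-methoxy-N-methyl-4-[(2R)-oxiran-2-yl]butanamide
Product: 8 (2S,4S)-2-(tert-butyldimethylsilyloxy)-4-(tert-butyldiphenylsilyloxy)-N-methoxy-N-methyl-4-[(2R)-oxiran-2-yl]butanamide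
Conditions: TBDPSCl, imidazole, DMAP (cat.), DMF, rt
Reagents that add atoms: tert-butyldiphenylsilyl chloride, CC(C)(C)[Si](Cl)(c1ccccc1)c1ccccc1
Why: Imidazole-mediated silylation leaves the epoxide intact and puts on C10 a bulky, weakly nucleophilic ether that should neither take part in the chlorocyclisation nor be lost when the C12 TBS ether is cleaved.

Step 7
Reactants: 9 trimethylsilylacetylene; 10 propargyl bromide
Product: 12 1-(trimethylsilyl)penta-1,4-diyne, via alkynylmagnesium chloride 11 (not isolated)
Conditions: i-PrMgCl, THF, 0 °C; then CuCl (cat.), 10, THF, 0 → 50 °C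
Reagents that add atoms: none
Why: CuCl-catalysed coupling of an alkynyl Grignard reagent with propargyl bromide is the standard route to skipped 1,4-diynes and should give direct substitution in preference to the allene.

Step 8
Reactants: 12 1-(trimethylsilyl)penta-1,4-diyne
Product: 14 (E)-1-iodo-5-(trimethylsilyl)pent-1-en-4-yne, via alkenylzirconocene chloride 13 (not isolated)
Conditions: Cp2Zr(H)Cl, THF, rt; then I2, 0 °C
Reagents that add atoms: iodine, II
Why: Hydrozirconation with Cp2Zr(H)Cl is a fast syn addition at the terminal alkyne that leaves the silyl-capped alkyne alone, and iodinolysis with retention then gives the E-alkenyl iodide.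

Step 9
Reactants: 14 (E)-1-iodo-5-(trimethylsilyl)pent-1-en-4-yne; 8 (2S,4S)-2-(tert-butyldimethylsilyloxy)-4-(tert-butyldiphenylsilyloxy)-N-methoxy-N-methyl-4-[(2R)-oxiran-2-yl]butanamide
Product: 17 (2S,4S,5R,7E)-2-(tert-butyldimethylsilyloxy)-4-(tert-butyldiphenylsilyloxy)-5-hydroxy-N-methoxy-N-methyl-11-(trimethylsilyl)undec-7-en-10-ynamide, via alkenyllithium 15 (not isolated), via alkenyldimethylalane 16 (not isolated)
Conditions: t-BuLi (2 equiv), Et2O, −78 °C; Me2AlCl, −78 °C; then 8, BF3·OEt2, −78 °C
Reagents that add atoms: none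
Why: Iodine–lithium exchange with retention of alkene geometry, transmetalation to the alkenylalane and BF3-promoted alkenylalane opening of the terminal epoxide at unhindered C8 should give the E-homoallylic alcohol with C9 untouched, the alane being too weak a nucleophile to attack the Weinreb amide.

Step 10
Reactants: 17 (2S,4S,5R,7E)-2-(tert-butyldimethylsilyloxy)-4-(tert-butyldiphenylsilyloxy)-5-hydroxy-N-methoxy-N-methyl-11-(trimethylsilyl)undec-7-en-10-ynamide
Product: 18 the C9 tert-butyl carbonate of 17, (2S,4S,5R,7E)-5-[(tert-butoxycarbonyl)oxy]-2-(tert-butyldimethylsilyloxy)-4-(tert-butyldiphenylsilyloxy)-N-methoxy-N-methyl-11-(trimethylsilyl)undec-7-en-10-ynamide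
Conditions: Boc2O, DMAP, MeCN, rt
Reagents that add atoms: di-tert-butyl dicarbonate, CC(C)(C)OC(=O)OC(=O)OC(C)(C)C
Why: DMAP-catalysed acylation with Boc2O turns the hindered C9 alcohol into the tert-butyl carbonate that will serve as the internal oxygen nucleophile, under conditions too mild to lactonise onto the amide.

Step 11
Reactants: 18 the C9 tert-butyl carbonate Weinreb amide; 19 ethylmagnesium bromide
Product: 20 tert-butyl (4S,6S,7R,9E)-4-(tert-butyldimethylsilyloxy)-6-(tert-butyldiphenylsilyloxy)-3-oxo-13-(trimethylsilyl)tridec-9-en-12-yn-7-yl carbonate (the C3–C15 carbonate with C13 ethyl ketone; 9R,10S,12S in target numbering)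
Conditions: THF, −20 → 0 °C; aq. NH4Cl
Reagents that add atoms: none
Why: In this Weinreb ketone synthesis the chelated tetrahedral intermediate stops over-addition, and the hindered tert-butyl carbonate is much less electrophilic than the amide at or below 0 °C, so the C13 ethyl ketone should form with C12 intact.

Step 12
Reactants: 20 the C9 tert-butyl carbonate with C13 ethyl ketone
Product: 21 (4R,6S)-4-[(1S,3S)-3-(tert-butyldimethylsilyloxy)-1-(tert-butyldiphenylsilyloxy)-4-oxohexyl]-6-[(1R)-1-chloro-4-(trimethylsilyl)but-3-ynyl]-1,3-dioxan-2-one (C7,C9 cyclic carbonate with the C6 chloride)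
Conditions: DCDMH, Ph3P=S (cat.), CH2Cl2, −40 → −10 °C, dark
Reagents that add atoms: 1,3-dichloro-5,5-dimethylhydantoin, CC1(C)N(Cl)C(=O)N(Cl)C1=O
Why: Lewis-base-activated DCDMH transfers electrophilic chlorine to the C6=C7 alkene, the carbonyl oxygen of the C9 tert-butyl carbonate opens the chloriranium ion at C7 anti to chlorine, and loss of the tert-butyl group as isobutene makes the capture irreversible. The closest known reaction is the iodo- or bromocarbonate cyclisation of homoallylic tert-butyl carbonates to syn-1,3-diol carbonates, run here with a chlorine electrophile. The 1,3-dioxan-2-one closes in a 6-exo mode by opening the chloriranium at its nearer carbon C7, the 7-endo attack at C6 being geometrically disfavoured. C7 (S) is controlled by C9 through a chair-like transition state in which the C10-bearing chain and the developing C6 chain are both equatorial, which gives the 1,3-syn carbonate, and C6 (R) follows from stereospecific anti addition across the E alkene. The step needs reaction at the alkene and not at the silyl alkyne, the ketone or the silyl ethers; this is secured by the higher nucleophilicity of the 1,2-dialkyl alkene, by the poor nucleophilicity of the TBDPS ether oxygen that could otherwise close a five-membered ring, and by working cold without acid so that the ketone does not enolise.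

Step 13
Reactants: 21 the C7,C9 cyclic carbonate
Product: 23 (3S,5S,6R)-3-(tert-butyldimethylsilyloxy)-5-(tert-butyldiphenylsilyloxy)-6-[(2S,3R)-3-chloro-2-hydroxyhex-5-ynyl]-2-ethyloxan-2-ol (C13 hemiketal, both anomers), via open-chain keto diol 22 (not isolated)
Conditions: K2CO3 (cat.), MeOH, 0 °C; pH 7 buffer as soon as the carbonate is consumed
Reagents that add atoms: none
Why: Base-catalysed transesterification (carbonate methanolysis) frees the C7 and C9 hydroxyls while the same methoxide protodesilylates the alkyne, the C9 hydroxyl then adds to the C13 ketone to give the six-membered hemiketal, and the short cold exposure is chosen because closure of the anti chlorohydrin to an epoxide should be much slower than carbonate cleavage.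

Step 14
Reactants: 23 the C13 hemiketal
Product: 24 the 2,6-cis oxane with free C7 hydroxyl, (6R,7S,9R,10S,12S,13S)-10-(tert-butyldiphenylsilyloxy)-12-(tert-butyldimethylsilyloxy)-6-chloro-9,13-epoxy C3–C15 chain with terminal C3 alkyne
Conditions: Et3SiH, BF3·OEt2, CH2Cl2/MeCN, −40 °C
Reagents that add atoms: none
Why: In this hemiketal (lactol) reduction BF3 ionises C13 to the cyclic oxocarbenium ion and Et3SiH delivers hydride axially onto the half-chair that keeps the C9 side chain pseudo-equatorial, which sets C13 (S) with the ethyl group cis to the C9 substituent, while the syn C7 hydroxyl cannot bridge to C13 without forcing its side chain under the ring.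

Step 15
Reactants: 24 the oxane C7 alcohol
Product: 25 the C7 acetate of 24
Conditions: Ac2O, pyridine, DMAP (cat.), CH2Cl2, 0 °C
Reagents that add atoms: acetic anhydride, CC(=O)OC(C)=O
Why: DMAP-catalysed acetylation of the only free hydroxyl installs the C7 acetate of the target with retention and protects this oxygen through the halogenations.

Step 16
Reactants: 25 the C7 acetate
Product: 26 the C12 alcohol (axial hydroxyl; C10 still TBDPS-protected)
Conditions: HF·pyridine, pyridine, THF, 0 °C → rt
Reagents that add atoms: none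
Why: Selective desilylation is expected because a secondary TBS ether is cleaved by buffered HF·pyridine far faster than a secondary TBDPS ether, and the acetate and the chloride are inert to these conditions.

Step 17
Reactants: 26 the C12 alcohol
Product: 27 the (12R)-bromide (equatorial bromine; C10 TBDPS ether)
Conditions: CBr4, P(n-Oct)3, toluene, 70 °C
Reagents that add atoms: carbon tetrabromide, BrC(Br)(Br)Br
Why: In this Appel-type bromination the axial C12 alkoxyphosphonium ion is displaced by bromide in an SN2 reaction, so C12 is inverted to the equatorial (12R) bromide in a non-ionising solvent that disfavours elimination.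

Step 18
Reactants: 27 the (12R)-bromide
Product: 28 the C10 alcohol (equatorial hydroxyl)
Conditions: TBAF, AcOH, THF, rt
Reagents that add atoms: none
Why: Fluoride cleaves the TBDPS ether, and buffering with acetic acid keeps the medium too weakly basic to hydrolyse the acetate or eliminate the halides.

Step 19
Reactants: 28 the C10 alcohol
Product: 29 the (10R)-chloride, (6R,7S,9R,10R,12R,13S)-7-acetoxy-12-bromo-6,10-dichloro-9,13-epoxy C3–C15 chain with terminal C3 alkyne
Conditions: CCl4, P(n-Oct)3, toluene, 80 °C
Reagents that add atoms: carbon tetrachloride, ClC(Cl)(Cl)Cl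
Why: In this Appel chlorination chloride attacks the equatorial C10 alkoxyphosphonium ion from the axial direction, which faces only the ring oxygen and the C12 hydrogen, giving the axial (10R) chloride by inversion, and the low free chloride concentration in toluene should limit exchange at the C12 bromide.

Step 20
Reactants: 29 the (10R)-chloride with terminal alkyne
Product: 31 the (3E)-3-iodoalkene, C3–C15 vinyl iodide, via alkenylzirconocene chloride 30 (not isolated)
Conditions: Cp2Zr(H)Cl (1.3 equiv), THF, 0 °C → rt; then I2, 0 °C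
Reagents that add atoms: iodine, II
Why: Hydrozirconation places zirconium at the terminal carbon by syn addition much faster than Cp2Zr(H)Cl reduces an acetate or an alkyl halide, and iodinolysis with retention gives the E-vinyl iodide.

Step 21
Reactants: 31 the (3E)-vinyl iodide; 9 trimethylsilylacetylene
Product: 32 the C1-trimethylsilyl derivative of the target enyne
Conditions: Pd(PPh3)4 (cat.), CuI (cat.), i-Pr2NH, THF, rt
Reagents that add atoms: none
Why: Sonogashira coupling of the vinyl iodide proceeds at room temperature with retention of the E geometry and leaves the secondary alkyl halides and the acetate alone.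

Step 22
Reactants: 32 the C1-silylated enyne
Product: 33 (3E,6R,7S,9R,10R,12R,13S)-7-acetoxy-12-bromo-6,10-dichloro-9,13-epoxypentadec-3-en-1-yne (target)
Conditions: TBAF, AcOH, THF, 0 °C
Reagents that add atoms: none
Why: Fluoride-induced protodesilylation of the alkynylsilane, buffered with acetic acid, should spare the acetate, the enyne geometry and the three halides.

## Compound list

1 | (S)-α-hydroxy-γ-butyrolactone [(3S)-3-hydroxyoxolan-2-one] | O[C@H]1CCOC1=O | starting material
2 | (3S)-3-(tert-butyldimethylsilyloxy)oxolan-2-one | CC(C)(C)[Si](C)(C)O[C@H]1CCOC1=O | intermediate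
3 | (2S)-2-(tert-butyldimethylsilyloxy)-4-hydroxy-N-methoxy-N-methylbutanamide | CON(C)C(=O)[C@H](CCO)O[Si](C)(C)C(C)(C)C | intermediate
4 | (2S)-2-(tert-butyldimethylsilyloxy)-N-methoxy-N-methyl-4-oxobutanamide | CON(C)C(=O)[C@H](CC=O)O[Si](C)(C)C(C)(C)C | intermediate
5 | vinylmagnesium bromide | C=C[Mg]Br | starting material
6 | (2S,4RS)-2-(tert-butyldimethylsilyloxy)-4-hydroxy-N-methoxy-N-methylhex-5-enamide (C10 epimers) | CON(C)C(=O)[C@H](CC(O)C=C)O[Si](C)(C)C(C)(C)C | intermediate
7 | (2S,4S)-2-(tert-butyldimethylsilyloxy)-4-hydroxy-N-methoxy-N-methyl-4-[(2R)-oxiran-2-yl]butanamide | CON(C)C(=O)[C@H](C[C@H](O)[C@H]1CO1)O[Si](C)(C)C(C)(C)C | intermediate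
8 | (2S,4S)-2-(tert-butyldimethylsilyloxy)-4-(tert-butyldiphenylsilyloxy)-N-methoxy-N-methyl-4-[(2R)-oxiran-2-yl]butanamide | CON(C)C(=O)[C@H](C[C@H](O[Si](c1ccccc1)(c1ccccc1)C(C)(C)C)[C@H]1CO1)O[Si](C)(C)C(C)(C)C | intermediate
9 | trimethylsilylacetylene | C#C[Si](C)(C)C | starting material
10 | propargyl bromide | C#CCBr | starting material
11 | [2-(trimethylsilyl)ethynyl]magnesium chloride | C[Si](C)(C)C#C[Mg]Cl | intermediate
12 | 1-(trimethylsilyl)penta-1,4-diyne | C[Si](C)(C)C#CCC#C | intermediate
13 | chloro[(1E)-5-(trimethylsilyl)pent-1-en-4-ynyl]zirconocene | C[Si](C)(C)C#CC/C=C/[Zr](Cl)(C1C=CC=C1)C1C=CC=C1 | intermediate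
14 | (E)-1-iodo-5-(trimethylsilyl)pent-1-en-4-yne | C[Si](C)(C)C#CC/C=C/I | intermediate
15 | [(1E)-5-(trimethylsilyl)pent-1-en-4-ynyl]lithium | C[Si](C)(C)C#CC/C=C/[Li] | intermediate
16 | dimethyl[(1E)-5-(trimethylsilyl)pent-1-en-4-ynyl]alane | C[Si](C)(C)C#CC/C=C/[Al](C)C | intermediate
17 | (2S,4S,5R,7E)-2-(tert-butyldimethylsilyloxy)-4-(tert-butyldiphenylsilyloxy)-5-hydroxy-N-methoxy-N-methyl-11-(trimethylsilyl)undec-7-en-10-ynamide | C[Si](C)(C)C#CC/C=C/C[C@@H](O)[C@@H](O[Si](c1ccccc1)(c1ccccc1)C(C)(C)C)C[C@H](O[Si](C)(C)C(C)(C)C)C(=O)N(C)OC | intermediate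
18 | C9 tert-butyl carbonate of 17 | C[Si](C)(C)C#CC/C=C/C[C@@H](OC(=O)OC(C)(C)C)[C@@H](O[Si](c1ccccc1)(c1ccccc1)C(C)(C)C)C[C@H](O[Si](C)(C)C(C)(C)C)C(=O)N(C)OC | intermediate
19 | ethylmagnesium bromide | CC[Mg]Br | starting material
20 | tert-butyl (4S,6S,7R,9E)-4-(tert-butyldimethylsilyloxy)-6-(tert-butyldiphenylsilyloxy)-3-oxo-13-(trimethylsilyl)tridec-9-en-12-yn-7-yl carbonate | C[Si](C)(C)C#CC/C=C/C[C@@H](OC(=O)OC(C)(C)C)[C@@H](O[Si](c1ccccc1)(c1ccccc1)C(C)(C)C)C[C@H](O[Si](C)(C)C(C)(C)C)C(=O)CC | intermediate
21 | (4R,6S)-4-[(1S,3S)-3-(tert-butyldimethylsilyloxy)-1-(tert-butyldiphenylsilyloxy)-4-oxohexyl]-6-[(1R)-1-chloro-4-(trimethylsilyl)but-3-ynyl]-1,3-dioxan-2-one | C[Si](C)(C)C#CC[C@@H](Cl)[C@@H]1C[C@@H](OC(=O)O1)[C@@H](O[Si](c2ccccc2)(c2ccccc2)C(C)(C)C)C[C@H](O[Si](C)(C)C(C)(C)C)C(=O)CC | intermediate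
22 | open-chain keto diol, (6R,7S,9R,10S,12S)-6-chloro-7,9-dihydroxy-10-(tert-butyldiphenylsilyloxy)-12-(tert-butyldimethylsilyloxy) C3–C15 chain with C13 ketone and terminal alkyne | C#CC[C@@H](Cl)[C@@H](O)C[C@@H](O)[C@@H](O[Si](c1ccccc1)(c1ccccc1)C(C)(C)C)C[C@H](O[Si](C)(C)C(C)(C)C)C(=O)CC | intermediate
23 | (3S,5S,6R)-3-(tert-butyldimethylsilyloxy)-5-(tert-butyldiphenylsilyloxy)-6-[(2S,3R)-3-chloro-2-hydroxyhex-5-ynyl]-2-ethyloxan-2-ol (C13 anomers) | C#CC[C@@H](Cl)[C@@H](O)C[C@H]1OC(O)(CC)[C@@H](O[Si](C)(C)C(C)(C)C)C[C@@H]1O[Si](c1ccccc1)(c1ccccc1)C(C)(C)C | intermediate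
24 | (2S,3R)-1-[(2R,3S,5S,6S)-5-(tert-butyldimethylsilyloxy)-3-(tert-butyldiphenylsilyloxy)-6-ethyloxan-2-yl]-3-chlorohex-5-yn-2-ol | C#CC[C@@H](Cl)[C@@H](O)C[C@H]1O[C@@H](CC)[C@@H](O[Si](C)(C)C(C)(C)C)C[C@@H]1O[Si](c1ccccc1)(c1ccccc1)C(C)(C)C | intermediate
25 | C7 acetate of 24 | C#CC[C@@H](Cl)[C@H](C[C@H]1O[C@@H](CC)[C@@H](O[Si](C)(C)C(C)(C)C)C[C@@H]1O[Si](c1ccccc1)(c1ccccc1)C(C)(C)C)OC(C)=O | intermediate
26 | C12 alcohol (12S, axial OH; C10 TBDPS ether; C7 acetate) | C#CC[C@@H](Cl)[C@H](C[C@H]1O[C@@H](CC)[C@@H](O)C[C@@H]1O[Si](c1ccccc1)(c1ccccc1)C(C)(C)C)OC(C)=O | intermediate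
27 | C12 bromide (12R, equatorial Br; C10 TBDPS ether; C7 acetate) | C#CC[C@@H](Cl)[C@H](C[C@H]1O[C@@H](CC)[C@H](Br)C[C@@H]1O[Si](c1ccccc1)(c1ccccc1)C(C)(C)C)OC(C)=O | intermediate
28 | C10 alcohol (10S, equatorial OH; 12R bromide; C7 acetate) | C#CC[C@@H](Cl)[C@H](C[C@H]1O[C@@H](CC)[C@H](Br)C[C@@H]1O)OC(C)=O | intermediate
29 | (2S,3R)-1-[(2R,3R,5R,6S)-5-bromo-3-chloro-6-ethyloxan-2-yl]-3-chlorohex-5-yn-2-yl acetate | C#CC[C@@H](Cl)[C@H](C[C@H]1O[C@@H](CC)[C@H](Br)C[C@H]1Cl)OC(C)=O | intermediate
30 | C3 alkenylzirconocene chloride from 29 (E) | Cl[Zr](/C=C/C[C@@H](Cl)[C@H](C[C@H]1O[C@@H](CC)[C@H](Br)C[C@H]1Cl)OC(C)=O)(C2C=CC=C2)C2C=CC=C2 | intermediate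
31 | (2S,3R,5E)-1-[(2R,3R,5R,6S)-5-bromo-3-chloro-6-ethyloxan-2-yl]-3-chloro-6-iodohex-5-en-2-yl acetate | I/C=C/C[C@@H](Cl)[C@H](C[C@H]1O[C@@H](CC)[C@H](Br)C[C@H]1Cl)OC(C)=O | intermediate
32 | C1-trimethylsilyl derivative of the target | C[Si](C)(C)C#C/C=C/C[C@@H](Cl)[C@H](C[C@H]1O[C@@H](CC)[C@H](Br)C[C@H]1Cl)OC(C)=O | intermediate
33 | (3E,6R,7S,9R,10R,12R,13S)-7-acetoxy-12-bromo-6,10-dichloro-9,13-epoxypentadec-3-en-1-yne | C#C/C=C/C[C@@H](Cl)[C@H](C[C@H]1O[C@@H](CC)[C@H](Br)C[C@H]1Cl)OC(C)=O | target

## Step count and risks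

Total steps: 22. Longest linear sequence: 20 steps (steps 1–6 and 9–22, from lactone 1); steps 7 and 8 make the diyne-derived fragment.

Steps most likely to fail:

Step 12. A chloriranium ion forms less reversibly than an iodiranium ion, so face selection at the alkene may be poorer than in the iodine series and the 1,3-syn ratio may erode. Chlorine transfer to the alkyne or to the ketone enol may also compete. The fallback sets out from 20 and comes back at 23. IBr in toluene at −85 °C should give the C6-iodo cyclic carbonate F1 by iodocarbonate cyclisation. K2CO3 in MeOH should then cleave the carbonate, close the C7 alkoxide onto C6 with inversion, remove the alkynyl silyl group and let the C9 hydroxyl add to the ketone, giving the trans-6,7-epoxide hemiketal F2. Opening of the epoxide at C6 with chloride (LiCl, AcOH, THF) inverts C6 a second time and returns chlorohydrin 23. Regioselection for C6 in this opening relies on the inductive deactivation of C7 by the C9 oxygen and would have to be checked.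

Step 17. The axial C12 leaving group has antiperiplanar hydrogens on C11 and C13, so elimination to an alkene or enol ether, or a hydride shift from C13, may compete with substitution at 70 °C. The fallback sets out from 26 and comes back at 27. Tf2O and pyridine in CH2Cl2 at −20 °C should give the C12 triflate F3, a discrete sulfonate with a far better leaving group. n-Bu4NBr in toluene at 0 °C → rt should then displace it with inversion at low temperature.

Step 9. Proton transfer from the doubly activated C5 methylene to the alkenyllithium before transmetalation, or BF3-induced rearrangement of the epoxide, may lower the yield of the union. The fallback sets out from 8 and comes back at 17. Opening of 8 with vinylmagnesium bromide 5 and CuI (cat.) in THF at −40 °C should give the terminal homoallylic alcohol F4. Cross-metathesis of F4 with allyl chloride and second-generation Grubbs catalyst in CH2Cl2 at 40 °C should give the E-allylic chloride F5, with the minor Z isomer to be removed. Coupling of F5 with trimethylsilylacetylene 9 (CuI, NaI, K2CO3, DMF, rt) by direct substitution at the primary allylic carbon should then give 17.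

Further compounds
F1 | step 12 | (4R,6S)-4-[(1S,3S)-3-(tert-butyldimethylsilyloxy)-1-(tert-butyldiphenylsilyloxy)-4-oxohexyl]-6-[(1R)-1-iodo-4-(trimethylsilyl)but-3-ynyl]-1,3-dioxan-2-one | C[Si](C)(C)C#CC[C@@H](I)[C@@H]1C[C@@H](OC(=O)O1)[C@@H](O[Si](c2ccccc2)(c2ccccc2)C(C)(C)C)C[C@H](O[Si](C)(C)C(C)(C)C)C(=O)CC
F2 | step 12 | trans-6,7-epoxide hemiketal: (3S,5S,6R)-3-(tert-butyldimethylsilyloxy)-5-(tert-butyldiphenylsilyloxy)-2-ethyl-6-{[(2S,3S)-3-(prop-2-ynyl)oxiran-2-yl]methyl}oxan-2-ol (C13 anomers) | C#CC[C@@H]1O[C@H]1C[C@H]2OC(O)(CC)[C@@H](O[Si](C)(C)C(C)(C)C)C[C@@H]2O[Si](c3ccccc3)(c3ccccc3)C(C)(C)C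
F3 | step 17 | C12 trifluoromethanesulfonate of 26 | C#CC[C@@H](Cl)[C@H](C[C@H]1O[C@@H](CC)[C@@H](OS(=O)(=O)C(F)(F)F)C[C@@H]1O[Si](c1ccccc1)(c1ccccc1)C(C)(C)C)OC(C)=O
F4 | step 9 | (2S,4S,5R)-2-(tert-butyldimethylsilyloxy)-4-(tert-butyldiphenylsilyloxy)-5-hydroxy-N-methoxy-N-methyloct-7-enamide | C=CC[C@@H](O)[C@@H](O[Si](c1ccccc1)(c1ccccc1)C(C)(C)C)C[C@H](O[Si](C)(C)C(C)(C)C)C(=O)N(C)OC
F5 | step 9 | (2S,4S,5R,7E)-2-(tert-butyldimethylsilyloxy)-4-(tert-butyldiphenylsilyloxy)-9-chloro-5-hydroxy-N-methoxy-N-methylnon-7-enamide | ClC/C=C/C[C@@H](O)[C@@H](O[Si](c1ccccc1)(c1ccccc1)C(C)(C)C)C[C@H](O[Si](C)(C)C(C)(C)C)C(=O)N(C)OC
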